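The earlier runs and the new flask stem from a simulated flask with made-up constants, and the scatter is random.

We fit no rate constants for this flask; one ratio read from the runs carries the argument.

| setting | cedar | oak | flask |
|---|---|---|---|
| substrate | 20 mM | 20 mM | 20 mM |
| other conformer | 20 mM | 40 mM | 20.0 mM |
| solid reagent | 24 mM | 24 mM | 24.0 mM |
| remark | the very flask that is asked about, followed so far | run made earlier |  |
| time |  |  | 25 h |

| run | time / h | target / % | isomer of the product A / % | substrate / % |
|---|---|---|---|---|
| cedar | 0.167 | 0.9 | 0 | 41.2 |
| cedar | 0.500 | 2.2 | 1.5 | 28.6 |
| cedar | 0.833 | 3.3 | 4.9 | 19.1 |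
| cedar | 1.33 | 4.2 | 9.1 | 12.7 |
| cedar | 2.00 | 5.1 | 15.8 | 9.9 |
| cedar | 2.50 | 5.1 | 21.6 | 7.9 |
| cedar | 3.00 | 6.9 | 25.3 | 6.9 |
| oak | 1.33 | 3.1 | 9.0 | 12.0 |
| oak | 2.00 | 4.3 | 14.8 | 10.7 |
| oak | 3.00 | 5.0 | 22.6 | 8.8 |
| oak | 5.00 | 4.8 | 25.5 | 8.7 |
| oak | 8.00 | 5.6 | 26.7 | 9.6 |
| oak | 12.0 | 5.3 | 26.1 | 8.8 |
| oak | 20.0 | 5.3 | 26.0 | 9.2 |

(scatter of a reading: 0.5 percentage points)

* the state of affairs at 25 h: stopped, and by what, or still going (for what has run out or reacted, a solid counts together with what of it has only dissolved; other conformer counts as not reacted) (forward and back rates have come level / the partner has run out first / it is still moving / all of the substrate has reacted)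
* amount of target at 25 h, in percent of the substrate and other conformer together charged
* amount of isomer of the product A at 25 h, in percent of the substrate and other conformer together charged

- solid, in amounts per volume of the solution: solid reagent
- at the start none of the solid reagent is in solution
- in a conversion other conformer counts as not yet reacted
- the reaction counts as stopped when no species that holds the substrate and other conformer together changes by six tenths of a point or more over the second half of the time

Read oak down the column of isomer of the product A. From 2.00 h to 3.00 h it gains 4.68 mM h⁻¹, and from there to 5.00 h it gains 0.870 mM h⁻¹. Substrate meanwhile reads 10.7%, 8.8%, 8.7%, so the rate falls by a larger factor than substrate does, and we suspect that something else has dropped.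

Now set cedar beside oak. At 3.00 h cedar's ratio of isomer of the product A to substrate is 3.67 and still climbing, which is higher than oak's final 2.83. A fixed ratio therefore does not explain oak's halt. Both flasks share 24 mM of solid reagent, so we take it as the limiting reagent.

From 8.00 h on, oak holds on average 19.0 mM of target plus isomer of the product A. Dividing by the solid charged gives the product per reagent, 0.792. It lies below one, so we expect part of the reagent to end in something unread.

For the cedar flask this gives a stop at 47.5% of target plus isomer of the product A. Cedar, at 32.2% and keeping its latest pace, gets there near 4.35 h, earlier than 25 h. Split as in oak's late rows, we expect 8.10% target and 39.4% isomer of the product A, and we expect the stop to come with the 24.0 mM of solid reagent charged used up.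

The forecast, which differs from us on the ending, says forward and back rates have come level, with 6.9% target and 34.5% isomer of the product A, holding of oak that “the partner has not run out”.

The flask gives: the partner has run out first, with 7.90% target and 38.7% isomer of the product A, together 46.6% against our 47.5%.

    partner + other conformer → isomer of the product A (k = 0.460 M⁻¹ min⁻¹)
    substrate + partner → target (k = 1.30 M⁻¹ min⁻¹)
    solid reagent ⇌ partner, rate k3*(cs3 - [partner]) while solid is left; crystals form when [partner] > cs3 (solubility = 11.0 mM, k = 0.0210 min⁻¹)
    target ⇌ isomer of the product B (K = 1.70, k = 0.0420 min⁻¹)
    substrate ⇌ other conformer (K = 6.00, k = 0.0230 min⁻¹)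

At 2.50 h solid reagent stood at 16.4% of its charge with [partner] 6.15 mM, and the steps to target and to isomer of the product A were both running. At 12.5 h the solid stood at 0% and [partner] at 0.0269 mM, and target and isomer of the product A then held their values up to 25 h, with 69% of the charged other conformer still there. Isomer of the product B, unread, ends at 13.4%; with it the products sum to 24.0 mM against 24.0 mM charged.

With other conformer at 34 mM and the same solid, the ratio gives 35.2% of target plus isomer of the product A. The computed neighbour holds 34.7%, with solid reagent at 0%.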